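In labdane numbering, ring B (C5–C6–C7–C8–C9–C10) holds a γ,δ-unsaturated acid retron, C20–C10–C9–C8=C17. It is therefore closed last by an Ireland–Claisen ring contraction: the silyl ketene acetal of an eight-membered lactone fused to ring A (C20 acyl carbon, O–C17 allylic bond, exocyclic E-C8=C9 olefin carrying the linalool-derived chain) rearranges transannularly through an enforced chair. One operation forms C9–C10 and ring B, the quaternary C10 with C20 as carboxyl, the C9 side chain anti to C20, the trans ring fusion and the 8(17)-methylene. Ring A comes from Evans alkylation, metathesis and dihydroxylation; the 7α-hydroxyl follows by allylic oxidation and ketone reduction.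

Key step: step 15

Remark on the chemistry: labdane numbering is used throughout and α/β refer to the usual drawing with C20 on C10 β, so the target has H5 α, the C9 side chain α (H9 β) and 2α,3α,7α oxygen substituents; (R)-(−)-linalool is assumed to be used in enantiopure form.

Step 1
Reactants: 1 (R)-(−)-linalool
Product: 2 (R)-linalool tert-butyldimethylsilyl ether
Conditions: TBSOTf, 2,6-lutidine, CH2Cl2, 0 °C
Reagents that add atoms: tert-butyldimethylsilyl triflate, CC(C)(C)[Si](C)(C)OS(=O)(=O)C(F)(F)F
Why: O-silylation of the hindered tertiary allylic alcohol with a silyl triflate and a non-nucleophilic base proceeds without ionisation, so the C13 stereocentre taken from the chiral pool is kept.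

Step 2
Reactants: 2 (R)-linalool tert-butyldimethylsilyl ether
Product: 3 (4R)-4-(tert-butyldimethylsilyloxy)-4-methylhex-5-enal
Conditions: O3, CH2Cl2, pyridine (cat.), Sudan Red 7B, −78 °C; then PPh3
Reagents that add atoms: ozone, [O-][O+]=O
Why: Ozonolysis is chemoselective for the electron-rich trisubstituted alkene over the monosubstituted vinyl group when stopped at the indicator end point, and reductive work-up should give the aldehyde that becomes C9.

Step 3
Reactants: 4 (R)-4-benzyloxazolidin-2-one; 5 3,3-dimethylpent-4-enoic acid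
Product: 6 (R)-4-benzyl-3-(3,3-dimethylpent-4-enoyl)oxazolidin-2-one
Conditions: 5, PivCl, Et3N, THF, −20 °C; then LiCl, 4, rt
Reagents that add atoms: none
Why: N-Acylation of the oxazolidinone through the mixed pivalic anhydride (attachment of the Evans auxiliary) needs no strong base and leaves the terminal alkene untouched.

Step 4
Reactants: 6 (R)-4-benzyl-3-(3,3-dimethylpent-4-enoyl)oxazolidin-2-one
Product: 7 tert-butyl (3R)-3-[(R)-4-benzyl-2-oxooxazolidine-3-carbonyl]-4,4-dimethylhex-5-enoate
Conditions: NaHMDS, THF, −78 °C; BrCH2CO2t-Bu, −78 to −40 °C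
Reagents that add atoms: tert-butyl bromoacetate, CC(C)(C)OC(=O)CBr
Why: Evans asymmetric alkylation, in which the chelated Z-sodium enolate is alkylated on the face opposite the benzyl group, should set C5 (R) next to the gem-dimethyl carbon.

Step 5
Reactants: 7 tert-butyl (3R)-3-[(R)-4-benzyl-2-oxooxazolidine-3-carbonyl]-4,4-dimethylhex-5-enoate
Product: 9 (4R)-4-(2-methylbut-3-en-2-yl)dihydrofuran-2(3H)-one, via hydroxy ester 8 (not isolated)
Conditions: LiBH4, H2O (1 equiv), Et2O, 0 °C; then TFA, CH2Cl2, rt
Reagents that add atoms: none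
Why: Chemoselective borohydride reduction of the imide releases the auxiliary and the primary alcohol, and acidolysis of the tert-butyl ester then triggers γ-lactonisation, C5 being non-epimerisable throughout.

Step 6
Reactants: 9 (4R)-4-(2-methylbut-3-en-2-yl)dihydrofuran-2(3H)-one
Product: 10 (3S,4R)-3-allyl-4-(2-methylbut-3-en-2-yl)dihydrofuran-2(3H)-one (trans)
Conditions: LDA, THF, −78 °C; allyl bromide, DMPU
Reagents that add atoms: allyl bromide, C=CCBr
Why: Alkylation of the lactone lithium enolate should occur anti to the bulky C5 substituent (trans product), and this C10 centre is later erased by enolisation.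

Step 7
Reactants: 10 (3S,4R)-3-allyl-4-(2-methylbut-3-en-2-yl)dihydrofuran-2(3H)-one
Product: 11 (3aR,7aS)-4,4-dimethyl-3a,4,7,7a-tetrahydroisobenzofuran-1(3H)-one (trans-fused)
Conditions: Grubbs II (5 mol %), CH2Cl2, 40 °C
Reagents that add atoms: none
Why: Ring-closing metathesis of the allyl and 1,1-dimethylallyl groups closes the six-membered ring A as its C2=C3 cyclohexene with loss of ethylene, without creating a stereocentre.

Step 8
Reactants: 11 (3aR,7aS)-4,4-dimethyl-3a,4,7,7a-tetrahydroisobenzofuran-1(3H)-one
Product: 12 trans-fused 5,6-cis-dihydroxy-4,4-dimethylhexahydroisobenzofuran-1(3H)-one, both OH cis to H-3a (labdane 2α,3α-diol)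
Conditions: OsO4 (cat.), NMO, acetone/H2O, rt
Reagents that add atoms: osmium tetroxide (catalytic carrier), O=[Os](=O)(=O)=O; N-methylmorpholine N-oxide, C[N+]1([O-])CCOCC1; water, O
Why: Catalytic syn-dihydroxylation should attack the ring-A alkene on the face of the axial H5, anti to the pseudoaxial C4 methyl of the trans-locked half-chair, which sets both carbinol centres (2α,3α) relative to C5.

Step 9
Reactants: 12 labdane 2α,3α-diol lactone
Product: 13 acetonide of 12 (2α,3α-isopropylidenedioxy lactone)
Conditions: 2,2-dimethoxypropane, PPTS, CH2Cl2, rt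
Reagents that add atoms: 2,2-dimethoxypropane, COC(C)(C)OC
Why: Acid-catalysed transketalisation of the cis-diol gives the isopropylidene acetal (acetonide protection), which masks both hydroxyls until after the ring contraction.

Step 10
Reactants: 13 2α,3α-isopropylidenedioxy lactone
Product: 14 ring-A seleno acid (10α-CO2H, 5β-CH2SePh, 2α,3α-acetonide on the 4,4-dimethylcyclohexane)
Conditions: PhSeSePh, NaH, THF; then HMPA, 13, reflux; aq. HCl
Reagents that add atoms: diphenyl diselenide, c1ccc(cc1)[Se][Se]c1ccccc1
Why: The soft, uncomplexed phenylselenolate should open the strained trans-fused lactone by SN2 alkyl–oxygen cleavage at the primary C6, which frees the C20 acid and installs a radical precursor without touching the ketal.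

Step 11
Reactants: 14 ring-A seleno acid
Product: 15 ring-A phosphonate acid (5β-CH2CH2CH(CO2Et)P(O)(OEt)2, mixture at the phosphonate carbon)
Conditions: (Me3Si)3SiH, AIBN, ethyl 2-(diethoxyphosphoryl)acrylate (3 equiv), toluene, 85 °C
Reagents that add atoms: ethyl 2-(diethoxyphosphoryl)acrylate, C=C(C(=O)OCC)P(=O)(OCC)OCC
Why: Giese radical conjugate addition of the primary C6 radical to the doubly activated acrylate, followed by hydrogen transfer from the silane, forms C6–C7, and the new phosphonate-bearing centre is destroyed in the next step.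

Step 12
Reactants: 15 ring-A phosphonate acid; 3 (4R)-4-(tert-butyldimethylsilyloxy)-4-methylhex-5-enal
Product: 16 (E)-enoate acid (ethyl ester at C17, C8=C9 with C17 trans to C11)
Conditions: NaH (2.2 equiv), THF/DMF, 0 °C to rt
Reagents that add atoms: none
Why: Horner–Wadsworth–Emmons olefination of the α-alkyl phosphonoacetate with the aldehyde should give mainly the E trisubstituted enoate (ester trans to C11) under thermodynamic control, the minor Z isomer being removed by chromatography.

Step 13
Reactants: 16 (E)-enoate acid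
Product: 17 (E)-hydroxy acid (seco acid, C17 allylic alcohol and C20 acid)
Conditions: DIBAL-H (4 equiv), CH2Cl2, −78 °C
Reagents that add atoms: none
Why: Hydride reduction of the conjugated ethyl ester to the allylic alcohol should proceed at −78 °C while the carboxylic acid is held as an unreactive aluminium carboxylate.

Step 14
Reactants: 17 (E)-hydroxy acid
Product: 18 eight-membered lactone (C20(=O)–O–C17, trans-fused to ring A at C5–C10, exocyclic E-C8=C9 alkylidene)
Conditions: MNBA, DMAP, Et3N, CH2Cl2 (2 mM), rt, slow addition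
Reagents that add atoms: none
Why: Shiina macrolactonisation under high dilution should close the eight-membered ring because the trans-1,2-disubstituted cyclohexane and the trigonal C8 pre-organise the chain and only the primary allylic hydroxyl is free.

Step 15
Reactants: 18 eight-membered lactone
Product: 21 (13R)-13-(tert-butyldimethylsilyloxy)-2α,3α-isopropylidenedioxy-9βH-labda-8(17),14-dien-20-oic acid, via silyl ketene acetal 19 (not isolated), via trimethylsilyl ester 20 (not isolated)
Conditions: LDA, TMSCl/Et3N, THF, −78 °C to rt; toluene, 80 °C; aq. citric acid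
Reagents that add atoms: none
Why: Kinetic deprotonation at C10 with in situ silylation gives the cyclic ketene acetal 19, whose C10=C20 bond is locked cis in the eight-membered ring (ring oxygen syn to C5), and on warming C10 bonds to the exocyclic C9 while O–C17 breaks in a concerted [3,3] shift; the closest known reaction type is the Ireland–Claisen rearrangement of allylic lactone silyl ketene acetals (Claisen ring contraction). Ring B closes transannularly by C9–C10 bond formation in a bicyclo[3.3.1]-like array in which the Claisen chair and the nascent cyclohexane chair share C10–C9–C8, a boat being excluded because the three-atom C5–C6–C7 strap cannot span it. C10 is controlled by the existing C5 centre, since only the chair with C4 equatorial on the forming ring (trans fusion, C20 axial) avoids a syn-axial clash between the gem-dimethyl carbon and C11. C9 is controlled by the olefin geometry, because the substituent trans to C17 (C11 in the E olefin) must take the Claisen-equatorial site, which is axial on ring B and anti to C20. The step thus needs the E olefin and the fixed ketene acetal geometry, both secured by the substrate, and the silyl ester 20 is hydrolysed on work-up.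

Step 16
Reactants: 21 labdadien-20-oic acid
Product: 22 (13R)-13-(tert-butyldimethylsilyloxy)-2α,3α-isopropylidenedioxy-9βH-labda-8(17),14-dien-20-ol
Conditions: LiAlH4, THF, 0 °C to reflux
Reagents that add atoms: none
Why: Hydride reduction of the hindered axial carboxylic acid should give the primary alcohol, while the ketal, silyl ether and unconjugated alkenes are inert.

Step 17
Reactants: 22 labdadien-20-ol
Product: 23 20-acetate of 22
Conditions: Ac2O, pyridine, DMAP (cat.), rt
Reagents that add atoms: acetic anhydride, CC(=O)OC(C)=O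
Why: Acetylation of the primary neopentyl alcohol is carried out while the ring-A diol is still masked, so that only O20 is acylated.

Step 18
Reactants: 23 20-acetate acetonide
Product: 24 20-acetoxy-13-(tert-butyldimethylsilyloxy)-9βH-labda-8(17),14-diene-2α,3α-diol
Conditions: AcOH/H2O/THF (3:1:1), 45 °C
Reagents that add atoms: none
Why: Mild acidic hydrolysis of the isopropylidene ketal should free the cis-diol, since the tertiary silyl ether, the primary acetate and the alkenes tolerate aqueous acetic acid.

Step 19
Reactants: 24 2α,3α-diol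
Product: 25 2α-angelate of 24 (3α-OH free)
Conditions: angelic acid, 2,4,6-trichlorobenzoyl chloride, Et3N, toluene, rt; then 24, 75 °C
Reagents that add atoms: angelic acid, C/C=C(C)\C(=O)O
Why: Yamaguchi-type esterification with the preformed mixed anhydride should acylate the unhindered equatorial 2α-OH in preference to the axial, neopentyl-flanked 3α-OH, and the absence of DMAP and the moderate temperature keep the Z (angeloyl) geometry.

Step 20
Reactants: 25 2α-angelate
Product: 26 3α,20-diacetoxy-2α-angeloyloxy-13-(tert-butyldimethylsilyloxy)-9βH-labda-8(17),14-diene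
Conditions: Ac2O, DMAP, pyridine, 40 °C
Reagents that add atoms: acetic anhydride, CC(=O)OC(C)=O
Why: DMAP-catalysed acetylation should esterify the remaining hindered axial 3α-OH, the tertiary silyl ether masking the only other hydroxyl.

Step 21
Reactants: 26 triester silyl ether
Product: 28 7-oxo derivative of 26 (8(17)-en-7-one), via 7-hydroxy epimers 27 (not isolated)
Conditions: SeO2 (0.5 equiv), t-BuOOH, CH2Cl2, rt; then Dess–Martin periodinane, NaHCO3
Reagents that add atoms: selenium dioxide, O=[Se]=O; tert-butyl hydroperoxide, CC(C)(C)OO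
Why: Catalytic SeO2 allylic oxidation (ene reaction then [2,3]-shift) should hydroxylate the ring CH2 next to the 1,1-disubstituted alkene, the equatorial tertiary C9–H, the conjugated angelate and the vinyl group without allylic hydrogens being unreactive, and Dess–Martin oxidation in the same flask converges both C7 epimers to the enone.

Step 22
Reactants: 28 8(17)-en-7-one
Product: 29 7α-hydroxy derivative (13-O-TBS ether of the target)
Conditions: (S)-Me-CBS, catecholborane, toluene, −78 °C
Reagents that add atoms: none
Why: Corey–Bakshi–Shibata reduction should deliver hydride to the β face to give the 7R (7α, axial) alcohol, the methylene-bearing C8 acting as the large group, and the axial C9 side chain blocks the α trajectory so that substrate and reagent control are matched.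

Step 23
Reactants: 29 13-O-TBS ether of the target
Product: 30 target, 3α,20-diacetoxy-2α-angeloyloxy-9βH-labda-8(17),14-diene-7α,13R-diol
Conditions: HF·pyridine, pyridine, THF, 0 °C to rt
Reagents that add atoms: none
Why: Fluoride-mediated desilylation of the tertiary silyl ether under buffered, non-basic conditions should leave the three esters and both allylic alcohols untouched.

Compound list

1 | (R)-(−)-linalool | C=C[C@](C)(O)CCC=C(C)C | starting material
2 | (R)-linalool tert-butyldimethylsilyl ether | C=C[C@](C)(O[Si](C)(C)C(C)(C)C)CCC=C(C)C | intermediate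
3 | (4R)-4-(tert-butyldimethylsilyloxy)-4-methylhex-5-enal | C=C[C@](C)(O[Si](C)(C)C(C)(C)C)CCC=O | intermediate
4 | (R)-4-benzyloxazolidin-2-one | O=C1OC[C@@H](Cc2ccccc2)N1 | starting material
5 | 3,3-dimethylpent-4-enoic acid | C=CC(C)(C)CC(=O)O | starting material
6 | (R)-4-benzyl-3-(3,3-dimethylpent-4-enoyl)oxazolidin-2-one | O=C1OC[C@@H](Cc2ccccc2)N1C(=O)CC(C)(C)C=C | intermediate
7 | tert-butyl (3R)-3-[(R)-4-benzyl-2-oxooxazolidine-3-carbonyl]-4,4-dimethylhex-5-enoate | O=C1OC[C@@H](Cc2ccccc2)N1C(=O)[C@H](CC(=O)OC(C)(C)C)C(C)(C)C=C | intermediate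
8 | tert-butyl (3R)-3-(hydroxymethyl)-4,4-dimethylhex-5-enoate | OC[C@H](CC(=O)OC(C)(C)C)C(C)(C)C=C | intermediate (not isolated)
9 | (4R)-4-(2-methylbut-3-en-2-yl)dihydrofuran-2(3H)-one | O=C1OC[C@@H](C(C)(C)C=C)C1 | intermediate
10 | (3S,4R)-3-allyl-4-(2-methylbut-3-en-2-yl)dihydrofuran-2(3H)-one | O=C1OC[C@@H](C(C)(C)C=C)[C@@H]1CC=C | intermediate
11 | (3aR,7aS)-4,4-dimethyl-3a,4,7,7a-tetrahydroisobenzofuran-1(3H)-one | O=C1OC[C@H]2C(C)(C)C=CC[C@H]12 | intermediate
12 | trans-fused 5,6-cis-dihydroxy-4,4-dimethylhexahydroisobenzofuran-1(3H)-one (labdane 2α,3α-diol) | O=C1OC[C@H]2C(C)(C)[C@H](O)[C@H](O)C[C@H]12 | intermediate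
13 | acetonide of 12 | O=C1OC[C@H]2C(C)(C)[C@@H]3OC(C)(C)O[C@@H]3C[C@H]12 | intermediate
14 | ring-A seleno acid (10α-CO2H, 5β-CH2SePh, 2α,3α-acetonide) | OC(=O)[C@H]1C[C@H]2OC(C)(C)O[C@H]2C(C)(C)[C@@H]1C[Se]c1ccccc1 | intermediate
15 | ring-A phosphonate acid | OC(=O)[C@H]1C[C@H]2OC(C)(C)O[C@H]2C(C)(C)[C@@H]1CCC(C(=O)OCC)P(=O)(OCC)OCC | intermediate
16 | (E)-enoate acid | OC(=O)[C@H]1C[C@H]2OC(C)(C)O[C@H]2C(C)(C)[C@@H]1CC/C(C(=O)OCC)=C\CC[C@@](C)(O[Si](C)(C)C(C)(C)C)C=C | intermediate
17 | (E)-hydroxy acid (seco acid) | OC(=O)[C@H]1C[C@H]2OC(C)(C)O[C@H]2C(C)(C)[C@@H]1CC/C(CO)=C\CC[C@@](C)(O[Si](C)(C)C(C)(C)C)C=C | intermediate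
18 | eight-membered lactone with exocyclic E-C8=C9 | O=C1OC/C(=C/CC[C@@](C)(O[Si](C)(C)C(C)(C)C)C=C)CC[C@H]2C(C)(C)[C@@H]3OC(C)(C)O[C@@H]3C[C@H]12 | intermediate
19 | trimethylsilyl ketene acetal of 18 | C[Si](C)(C)O/C1=C2\C[C@H]3OC(C)(C)O[C@H]3C(C)(C)[C@@H]2CC/C(=C\CC[C@@](C)(O[Si](C)(C)C(C)(C)C)C=C)CO1 | intermediate (not isolated)
20 | trimethylsilyl ester of 21 | C=C[C@](C)(O[Si](C)(C)C(C)(C)C)CC[C@@H]1C(=C)CC[C@H]2C(C)(C)[C@@H]3OC(C)(C)O[C@@H]3C[C@]12C(=O)O[Si](C)(C)C | intermediate (not isolated)
21 | (13R)-13-(tert-butyldimethylsilyloxy)-2α,3α-isopropylidenedioxy-9βH-labda-8(17),14-dien-20-oic acid | C=C[C@](C)(O[Si](C)(C)C(C)(C)C)CC[C@@H]1C(=C)CC[C@H]2C(C)(C)[C@@H]3OC(C)(C)O[C@@H]3C[C@]12C(=O)O | intermediate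
22 | corresponding 20-ol | C=C[C@](C)(O[Si](C)(C)C(C)(C)C)CC[C@@H]1C(=C)CC[C@H]2C(C)(C)[C@@H]3OC(C)(C)O[C@@H]3C[C@]12CO | intermediate
23 | corresponding 20-acetate | C=C[C@](C)(O[Si](C)(C)C(C)(C)C)CC[C@@H]1C(=C)CC[C@H]2C(C)(C)[C@@H]3OC(C)(C)O[C@@H]3C[C@]12COC(C)=O | intermediate
24 | 20-acetoxy-13-(tert-butyldimethylsilyloxy)-9βH-labda-8(17),14-diene-2α,3α-diol | C=C[C@](C)(O[Si](C)(C)C(C)(C)C)CC[C@@H]1C(=C)CC[C@H]2C(C)(C)[C@H](O)[C@H](O)C[C@]12COC(C)=O | intermediate
25 | 2α-angelate of 24 | C=C[C@](C)(O[Si](C)(C)C(C)(C)C)CC[C@@H]1C(=C)CC[C@H]2C(C)(C)[C@H](O)[C@H](OC(=O)/C(C)=C\C)C[C@]12COC(C)=O | intermediate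
26 | 3α,20-diacetoxy-2α-angeloyloxy-13-(tert-butyldimethylsilyloxy)-9βH-labda-8(17),14-diene | C=C[C@](C)(O[Si](C)(C)C(C)(C)C)CC[C@@H]1C(=C)CC[C@H]2C(C)(C)[C@H](OC(C)=O)[C@H](OC(=O)/C(C)=C\C)C[C@]12COC(C)=O | intermediate
27 | 7-hydroxy derivative of 26 (both C7 epimers) | C=C[C@](C)(O[Si](C)(C)C(C)(C)C)CC[C@@H]1C(=C)C(O)C[C@H]2C(C)(C)[C@H](OC(C)=O)[C@H](OC(=O)/C(C)=C\C)C[C@]12COC(C)=O | intermediate (not isolated)
28 | 7-oxo derivative of 26 | C=C[C@](C)(O[Si](C)(C)C(C)(C)C)CC[C@@H]1C(=C)C(=O)C[C@H]2C(C)(C)[C@H](OC(C)=O)[C@H](OC(=O)/C(C)=C\C)C[C@]12COC(C)=O | intermediate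
29 | 13-O-TBS ether of the target (7α-OH) | C=C[C@](C)(O[Si](C)(C)C(C)(C)C)CC[C@@H]1C(=C)[C@H](O)C[C@H]2C(C)(C)[C@H](OC(C)=O)[C@H](OC(=O)/C(C)=C\C)C[C@]12COC(C)=O | intermediate
30 | CNP0147212.1, 3α,20-diacetoxy-2α-angeloyloxy-9βH-labda-8(17),14-diene-7α,13R-diol | C=C[C@](C)(O)CC[C@@H]1C(=C)[C@H](O)C[C@H]2C(C)(C)[C@H](OC(C)=O)[C@H](OC(=O)/C(C)=C\C)C[C@]12COC(C)=O | target

Total step count: 23. Longest linear sequence: 21 steps (steps 3 to 23); steps 1 and 2 form the side-chain branch that joins in step 12.

Steps most likely to fail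

Step 15. What may go wrong: incomplete enolisation at the hindered tertiary C10–H, loss of the enolate through ketene formation before silylation, or a rearrangement slow enough to leak through the alternative chair and give the cis-fused acid. The fallback is a stepwise polar closure of the same C9–C10 bond. It sets out from hydroxy acid 17: methylation with TMSCHN2 should give the hydroxy methyl ester F1, and MsCl/LiCl/2,4,6-collidine should convert its allylic alcohol into the allylic chloride F2. KHMDS (THF, −78 to 0 °C) should then trigger a 6-exo intramolecular SN2′ C-allylation of the C10 ester enolate at C9, with loss of chloride, to give the decalin methyl ester F3. Reduction of F3 with LiAlH4 returns to the route at alcohol 22. The ring fusion is less firmly controlled in this variant than in the concerted process.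

Step 14. What may go wrong: intermolecular acylation (diolide and oligomer formation) outrunning the entropically disfavoured eight-membered ring closure. The fallback activates the alcohol instead of the acid: an intramolecular Mitsunobu esterification (PPh3, DIAD, toluene, high dilution), in which the carboxylate displaces the oxyphosphonium group at the primary allylic C17 in an SN2 step. It sets out from 17 and returns at lactone 18 without any new intermediate; competing SN2′ attack at C9 would have to be watched.

Step 19. What may go wrong: poor discrimination between the two cis hydroxyls (bis-acylation or acylation at O3) and isomerisation of the angeloyl group to tigloyl on prolonged heating. The fallback inverts the order of the two acylations and lets stereoelectronics choose the site. From diol 24, trimethyl orthoacetate/CSA should give the cyclic 2,3-orthoacetate F4, whose mild aqueous acid opening delivers the axial ester, the 3α-acetate 2α-alcohol F5. Angeloylation of the single free equatorial hydroxyl with the same mixed anhydride should then give 26 directly, where the route is rejoined (25 is bypassed); acetate migration from O3 to O2 under the acylation conditions is the point to control.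

Further compounds

F1 | step 15 | hydroxy methyl ester (methyl ester of 17) | COC(=O)[C@H]1C[C@H]2OC(C)(C)O[C@H]2C(C)(C)[C@@H]1CC/C(CO)=C\CC[C@@](C)(O[Si](C)(C)C(C)(C)C)C=C
F2 | step 15 | allylic chloride | COC(=O)[C@H]1C[C@H]2OC(C)(C)O[C@H]2C(C)(C)[C@@H]1CC/C(CCl)=C\CC[C@@](C)(O[Si](C)(C)C(C)(C)C)C=C
F3 | step 15 | decalin methyl ester (methyl ester of 21) | C=C[C@](C)(O[Si](C)(C)C(C)(C)C)CC[C@@H]1C(=C)CC[C@H]2C(C)(C)[C@@H]3OC(C)(C)O[C@@H]3C[C@]12C(=O)OC
F0 | step 14 | none | none
F4 | step 19 | cyclic 2,3-orthoacetate of 24 | C=C[C@](C)(O[Si](C)(C)C(C)(C)C)CC[C@@H]1C(=C)CC[C@H]2C(C)(C)[C@@H]3OC(C)(OC)O[C@@H]3C[C@]12COC(C)=O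
F5 | step 19 | 3α-acetate 2α-alcohol | C=C[C@](C)(O[Si](C)(C)C(C)(C)C)CC[C@@H]1C(=C)CC[C@H]2C(C)(C)[C@H](OC(C)=O)[C@H](O)C[C@]12COC(C)=O
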